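I decide to reckon these flasks from one quantity, the ligand surplus, which is the added ligand left over once each catalyst has taken one ligand, written as a fraction of the catalyst charge: 75.0%.

| setting | eta | gamma | epsilon |
|---|---|---|---|
| substrate | 0.20 M | 0.20 M | 0.20 M |
| reagent | 0.500 M | 0.500 M | 0.500 M |
| catalyst | 2.0 mM | 2.0 mM | 2.0 mM |
| added ligand | 3.5 mM | 3.5 mM | 3.5 mM |
| temperature | 20 °C | 0 °C | −20 °C |
| time | 8.0 h | 8.0 h | 8.0 h |

    substrate + reagent + catalyst → catalyst + target (k1 = 830 L² mol⁻² h⁻¹, Ea1 = 52.0 kJ mol⁻¹)
    catalyst + added ligand ⇌ idle complex, settled at all times (K2 = 18000 L mol⁻¹, ΔH2 = 25.0 kJ mol⁻¹)
    (constants at 0 °C)

1. which flask leads in amount of target, in percent of the substrate charged ("all alike" within 1.5 percentage points) (eta / gamma / epsilon / all alike)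
2. how much target is there at the end, in percent of the substrate charged: eta
3. how much target is there at the end, in percent of the substrate charged: gamma
4. how much target is there at the end, in percent of the substrate charged: epsilon

- all constants are for 0 °C and move with temperature by the activation energies and enthalpies

The first rung is the binding, which is kept at balance, and since step 1 gives its catalyst back and consumes no ligand, I expect the split between free catalyst and idle complex to stay as it starts. I solve that split at both ends. Where ligand is in surplus and binding is strong, the free share of the catalyst is one over the product of binding constant and surplus, and for gamma that product is 27.0, which gives 3.70%. Where catalyst exceeds ligand and binding is strong, the free share is that excess over the catalyst charge. Joining the ends by the full balance gives gamma a free share of 3.42%, so nearly all of the catalyst in gamma stands idle.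

The next rung is the loss of substrate. I treat it as pseudo-first-order, with the reagent held at its charge, and for gamma the working constant is 0.0284 h⁻¹. Its time of 35.2 h is longer than the 8.0 h of the run, so I commit to 20.3% of the substrate converted in gamma, at a cost of 8.13% of the reagent's own charge.

Temperature comes last. From epsilon to eta step 1 speeds up by a factor of 29, and over the same span binding strengthens by 5.06, which is that factor raised to the ratio of the two energies. Taking the free share at the surplus end of my solution, as one over the binding constant and surplus, I estimate that the working constant rises by 5.76 over that span, an apparent activation energy of 27.0 kJ mol⁻¹, so I choose eta as the leader. My hand stops at gamma's number and this ratio.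

The forecast names eta and gives 38.5% for eta, 19.6% for gamma and 7.7% for epsilon, holding that "the rate constant rises about thirtyfold and wins".

The simulation gives 38.5% in eta, 19.6% in gamma and 7.66% in epsilon, so eta leads. At 8.00 h gamma holds 3.42% of its catalyst free and 44.8% of its added ligand, while the surplus, taken against the ligand charge, is 42.9%. For a neighbour of epsilon charged with 0.0080 M of catalyst, the extra catalyst first covers the surplus, and what remains is 56.2% of the new charge, the other end of my solution. That neighbour reads 57.5% free at 8.00 h and holds 85.3% target.

The numbers of this flask were set for the occasion; the rest is arithmetic.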